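**Assumption:** the SMILES corresponds to the natural cis-pterocarpan, (6aR,11aR). I checked this by CIP analysis of both stereocentres. I also assume a commercial ketoreductase (KRED) panel contains a member that gives the cis-(3R,4R) alcohol by dynamic kinetic resolution (DKR).

## Retrosynthetic overview
1. The target comes from a (3R,4R)-cis-isoflavan-4-ol bis-MOM ether by MOM cleavage and cis-selective closure of the dihydrofuran ring through a benzylic cation. This is the last ring formed, and C6a is retained.
2. That alcohol comes from a racemic isoflavanone by KRED-catalysed DKR, which sets C3 and C4. The isoflavanone comes from the isoflavone by L-Selectride 1,4-reduction.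
3. The isoflavone comes from a Suzuki coupling of 3-iodo-pyranochromone **7** with aryl-Bpin **14**. The B-ring dimethylchromene is closed last by phenol–prenal annulation.
4. Ring order:
   - A-ring pyran: the C8-bromo blocker forces the linear regiochemistry, and the bromine is removed afterwards.
   - Chromone ring.
   - B-ring benzene, built by directed ortho-metalation (prenyl, then O, then B).
   - Biaryl, then B-ring pyran, then the chromanone CH₂ after reduction, then the dihydrofuran.
5. All carbon comes from achiral resorcinols, AcOH, prenal and prenyl bromide.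

## Route

**Step 1**
Reactants: **1** 2-bromoresorcinol
Product: **2** 1-(3-bromo-2,4-dihydroxyphenyl)ethan-1-one
Conditions: AcOH, BF₃·OEt₂, 90 °C
Reagents that add atoms: acetic acid, CC(=O)O
Why: Friedel–Crafts (Nencki-type) acylation goes para to one OH and ortho to the other (C4), leaving the bromine between the two oxygens as a blocking group.

**Step 2**
Reactants: **2**; **3** 3-methylbut-2-enal (prenal)
Product: **4** 1-(8-bromo-7-hydroxy-2,2-dimethyl-2H-chromen-6-yl)ethan-1-one
Conditions: pyridine, 115 °C, sealed tube
Reagents that add atoms: none beyond reactant **3**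
Why: phenol–enal annulation (condensation then oxa-6π-electrocyclization) can only occur at C5, because C3 carries Br and the 2-OH is chelated, so only the linear pyran forms.

**Step 3**
Reactants: **4**
Product: **5** 1-(7-hydroxy-2,2-dimethyl-2H-chromen-6-yl)ethan-1-one
Conditions: Bu₃SnH, AIBN (cat.), toluene, 110 °C
Reagents that add atoms: none
Why: radical hydrodebromination removes the blocker. The aryl bromide is reduced selectively, and the ketone and chromene are not touched.

**Step 4**
Reactants: **5**
Product: **6** (E)-3-(dimethylamino)-1-(7-hydroxy-2,2-dimethyl-2H-chromen-6-yl)prop-2-en-1-one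
Conditions: DMF-DMA, toluene, reflux
Reagents that add atoms: DMF-DMA, CN(C)C(OC)OC
Why: condensation of the acetyl methyl group with the amide acetal gives the enaminone. The only phenol is the chelated one, so no competing O-methylation occurs.

**Step 5**
Reactants: **6**
Product: **7** 3-iodo-8,8-dimethyl-4H,8H-pyrano[3,2-g]chromen-4-one
Conditions: I₂ (1.1 equiv), CHCl₃, 0 °C to rt
Reagents that add atoms: iodine, II
Why: α-iodination of the enaminone followed by phenol addition–elimination (loss of Me₂NH) closes the chromone. The enaminone carbon is far more nucleophilic than the chromene alkene.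

**Step 6**
Reactants: **8** resorcinol
Product: **9** 1,3-bis(methoxymethoxy)benzene
Conditions: NaH, MOMCl, THF/DMF, 0 °C
Reagents that add atoms: MOMCl, COCCl
Why: Williamson-type bis-MOM protection installs directing groups for ortho-metalation.

**Step 7**
Reactants: **9**; **10** prenyl bromide
Product: **11** 1,3-bis(methoxymethoxy)-2-(3-methylbut-2-en-1-yl)benzene
Conditions: n-BuLi, THF, 0 °C; then CuI (10 mol%), prenyl bromide, −20 °C to rt
Reagents that add atoms: none beyond reactant **10**
Why: directed ortho-metalation occurs at the doubly activated C2, and Cu-catalysed SN2 alkylation gives the normal (not reverse) prenyl group.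

**Step 8**
Reactants: **11**
Product: **12** 2,4-bis(methoxymethoxy)-3-(3-methylbut-2-en-1-yl)phenol
Conditions: n-BuLi, TMEDA, THF, −20 °C; B(OMe)₃, −78 °C to rt; then 30% H₂O₂, 2 M NaOH, 0 °C
Reagents that add atoms: hydrogen peroxide, OO (supplies the phenol O); B(OMe)₃, COB(OC)OC, leaves no atoms
Why: with C2 blocked, lithiation is directed to the equivalent C4/C6 position, and borate oxidation gives the phenol, which will become the B-ring C5'–O of the chromene.

**Step 9**
Reactants: **12**
Product: **13** tert-butyl{2,4-bis(methoxymethoxy)-3-prenylphenoxy}dimethylsilane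
Conditions: TBSCl, imidazole, DMF, rt
Reagents that add atoms: TBSCl, CC(C)(C)[Si](C)(C)Cl
Why: silylation gives a non-directing aryl silyl ether, so the next lithiation is controlled by the OMOM group.

**Step 10**
Reactants: **13**
Product: **14** aryl-Bpin (2-[3-prenyl-2,4-bis(MOM-oxy)-5-(TBS-oxy)phenyl]-4,4,5,5-tetramethyl-1,3,2-dioxaborolane)
Conditions: n-BuLi, THF, −78 °C; then iPrOBpin, −78 °C to rt
Reagents that add atoms: iPrOBpin, CC(C)OB1OC(C)(C)C(C)(C)O1
Why: directed ortho-metalation ortho to the OMOM at C2' is the only strongly directed site left, and the Bpin ester is bench-stable for the coupling.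

**Step 11**
Reactants: **7**; **14**
Product: **15** isoflavone (3-aryl-chromone, aryl = 5'-OTBS-2',4'-bis-OMOM-3'-prenyl)
Conditions: Pd(PPh₃)₄ (5 mol%), Na₂CO₃, DME/H₂O 4:1, 85 °C
Reagents that add atoms: none
Why: Suzuki–Miyaura coupling of the reactive vinyl iodide with the aryl pinacol boronate joins the two halves without affecting the three alkenes.

**Step 12**
Reactants: **15**
Product: **16** isoflavone with free 5'-OH
Conditions: TBAF, AcOH (1:1), THF, 0 °C
Reagents that add atoms: none
Why: fluoride-mediated desilylation, buffered with AcOH so the chromone C2 is not attacked and the MOM groups stay.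

**Step 13**
Reactants: **16**; **3** prenal
Product: **17** bis(dimethylchromene) isoflavone (B-ring pyran closed at C6')
Conditions: prenal (5 equiv), pyridine, 115 °C, sealed tube
Reagents that add atoms: none beyond reactant **3**
Why: phenol–enal annulation can only occur at C6' (C4' is OMOM), so regiochemistry is unambiguous, and the MOM ethers tolerate pyridine.

**Step 14**
Reactants: **17**
Product: **18** racemic isoflavanone
Conditions: L-Selectride (1.1 equiv), THF, −78 °C; then NH₄Cl(aq)
Reagents that add atoms: none
Why: conjugate (1,4) hydride addition to the chromone C2 followed by enolate protonation gives the isoflavanone with an epimerizable C3 (racemic) and leaves the isolated alkenes untouched.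

**Step 15**
Reactants: **18**
Product: **19** (3R,4R)-cis-isoflavan-4-ol bis-MOM ether
Conditions: ketoreductase (KRED, an NADPH-dependent oxidoreductase, EC 1.1.1.x; panel hit), NADP⁺ (cat.), iPrOH (15% v/v, cofactor recycling), KPi pH 7.5, DMSO 10% v/v, 30 °C
Reagents that add atoms: none
Why: DKR. The acidic C3–H of the isoflavanone epimerizes at pH 7.5, and the enzyme reduces only the (3R)-ketone on one face of C=O, giving cis-(3R,4R) (the configuration of the natural vestitone-reductase product). This sets C3 and C4, the first stereocentres, by asymmetric catalysis.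

**Step 16**
Reactants: **19**
Product: **20** Lespecyrtin E4 (6aR,11aR)
Conditions: 2 M HCl/THF/MeOH (1:2:2), 40 °C, 6 h
Reagents that add atoms: none
Why: acid removes both aryl MOM ethers, and the free 2'-OH captures the para-alkoxy-stabilised C4 benzylic cation in an SN1 etherification that can only close cis-fused (ring strain), giving 11aR. C3 is not involved, so it becomes 6aR with no loss of ee.

## Compound list
1 | 2-bromoresorcinol | Oc1cccc(O)c1Br | starting material
2 | 1-(3-bromo-2,4-dihydroxyphenyl)ethan-1-one | CC(=O)c1ccc(O)c(Br)c1O | intermediate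
3 | 3-methylbut-2-enal (prenal) | CC(C)=CC=O | starting material
4 | 1-(8-bromo-7-hydroxy-2,2-dimethyl-2H-chromen-6-yl)ethan-1-one | CC(=O)c1cc2C=CC(C)(C)Oc2c(Br)c1O | intermediate
5 | 1-(7-hydroxy-2,2-dimethyl-2H-chromen-6-yl)ethan-1-one | CC(=O)c1cc2C=CC(C)(C)Oc2cc1O | intermediate
6 | (E)-enaminone of 5 | CN(C)/C=C/C(=O)c1cc2C=CC(C)(C)Oc2cc1O | intermediate
7 | 3-iodo-8,8-dimethyl-4H,8H-pyrano[3,2-g]chromen-4-one | O=C1C(I)=COc2cc3OC(C)(C)C=Cc3cc12 | intermediate
8 | resorcinol | Oc1cccc(O)c1 | starting material
9 | 1,3-bis(methoxymethoxy)benzene | COCOc1cccc(OCOC)c1 | intermediate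
10 | prenyl bromide | CC(C)=CCBr | starting material
11 | 1,3-bis(MOM-oxy)-2-prenylbenzene | COCOc1cccc(OCOC)c1CC=C(C)C | intermediate
12 | 2,4-bis(MOM-oxy)-3-prenylphenol | Oc1ccc(OCOC)c(CC=C(C)C)c1OCOC | intermediate
13 | TBS ether of 12 | CC(C)(C)[Si](C)(C)Oc1ccc(OCOC)c(CC=C(C)C)c1OCOC | intermediate
14 | aryl-Bpin | CC(C)(C)[Si](C)(C)Oc1cc(B2OC(C)(C)C(C)(C)O2)c(OCOC)c(CC=C(C)C)c1OCOC | intermediate
15 | isoflavone, 5'-OTBS | O=C1C(c2cc(O[Si](C)(C)C(C)(C)C)c(OCOC)c(CC=C(C)C)c2OCOC)=COc2cc3OC(C)(C)C=Cc3cc12 | intermediate
16 | isoflavone, 5'-OH | O=C1C(c2cc(O)c(OCOC)c(CC=C(C)C)c2OCOC)=COc2cc3OC(C)(C)C=Cc3cc12 | intermediate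
17 | bis-chromene isoflavone | O=C1C(c2c3C=CC(C)(C)Oc3c(OCOC)c(CC=C(C)C)c2OCOC)=COc2cc3OC(C)(C)C=Cc3cc12 | intermediate
18 | racemic isoflavanone | O=C1C(c2c3C=CC(C)(C)Oc3c(OCOC)c(CC=C(C)C)c2OCOC)COc2cc3OC(C)(C)C=Cc3cc12 | intermediate
19 | (3R,4R)-cis-isoflavan-4-ol bis-MOM ether | O[C@H]1c2cc3C=CC(C)(C)Oc3cc2OC[C@H]1c1c2C=CC(C)(C)Oc2c(OCOC)c(CC=C(C)C)c1OCOC | intermediate
20 | Lespecyrtin E4 | CC(C)=CCc1c(O)c2c(c3c1O[C@H]1c4cc5c(cc4OC[C@@H]31)OC(C)(C)C=C5)C=CC(C)(C)O2 | target

## Totals
- Total steps: 16.
- Longest linear sequence: 11 steps (steps 1–5 then 11–16, or steps 6–10 then 11–16).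

## Three steps most likely to fail
1. **Step 15 (KRED DKR).** The substrate is bulky, with a 2,6-disubstituted 3-aryl group, and the enzyme may not give cis-(3R,4R) selectively.
   - Fallback: chemocatalytic Ru–TsDPEN asymmetric transfer hydrogenation/DKR (HCO₂H/Et₃N) of **18**, which also gives the cis-alcohol.
2. **Step 16 (acid cascade).** Competing isoflavene elimination (which would erase C3), prenyl-phenol cyclisation, or MeOH trapping.
   - Fallback: remove the MOM groups first with ZnBr₂/n-PrSH. Then use a trans-selective KRED variant and close the ring by intramolecular Mitsunobu etherification (SN2 inversion, no cation).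
3. **Step 13 (annulation on the crowded phenol).** Slow reaction or decomposition of **16** at 115 °C.
   - Fallback: O-propargylation with 3-chloro-3-methylbut-1-yne (K₂CO₃, KI), followed by thermal propargyl Claisen cyclisation (PhNEt₂, 180 °C) to form the chromene.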